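**Plan**
- Retrosynthesis cuts, in order: the O–Si bond at C7; the two ring B bonds C1'–C2' and C3'–C4' (benzoate back to a 2-pyrone plus 1,1-dimethoxyethene); the C8–O ether bond; the C7–aryl bond to ring A; and the pyrone back to galactaric acid.
- Enabling feature: ring B is a benzoate whose C1' (ester), C3' (methoxy) and C4' (ether oxygen) correspond to C6, the acetal carbon and C3 of a 3-alkoxy-2-pyrone-6-carboxylate/ketene acetal pair; the lactone CO2 bridge between C1' and C4' is expelled.
- Forward: ring A arrives intact as an aryl Grignard reagent and is joined to a lactate-derived Weinreb amide (chain C7–C8–C9). The pyrone from galactaric acid is attached at C8 by Mitsunobu etherification. Ring B, the only ring built, closes last by cycloaddition, followed by desilylation.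
- Stereochemistry: C8 comes from methyl (R)-lactate and is inverted once (R to S) in the Mitsunobu step. C7 (S) is set by chelation-controlled Zn(BH4)2 reduction, anti to the C8 benzyloxy group.

Key step: step 10

Remark: the target is the threo (7S,8S) isomer as drawn. C7 is the benzylic carbinol carbon, C8 the ether-bearing carbon, C9 the methyl group; ring A is the trimethoxyphenyl ring and primed locants belong to ring B.

**Route**

Step 1
Reactants: 1 methyl (R)-lactate
Product: 2 methyl (2R)-2-(benzyloxy)propanoate
Conditions: benzyl 2,2,2-trichloroacetimidate, TfOH (cat.), cyclohexane/CH2Cl2, rt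
Reagents that add atoms: benzyl 2,2,2-trichloroacetimidate, ClC(Cl)(Cl)C(=N)OCc1ccccc1
Why: Acid-catalysed O-alkylation with a benzyl trichloroacetimidate runs under non-basic conditions that leave the α-stereocentre (R) untouched, and the benzyl ether is the chelating group needed in step 4.

Step 2
Reactants: 2 methyl (2R)-2-(benzyloxy)propanoate
Product: 3 (2R)-2-(benzyloxy)-N-methoxy-N-methylpropanamide
Conditions: MeNHOMe·HCl, iPrMgCl, THF, −20 to 0 °C; aq NH4Cl
Reagents that add atoms: N,O-dimethylhydroxylamine hydrochloride, CNOC.Cl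
Why: Weinreb amide formation by aminolysis of the methyl ester with the chloromagnesium amide of N,O-dimethylhydroxylamine is fast at low temperature, so the α-alkoxy stereocentre should not epimerise.

Step 3
Reactants: 3 (2R)-2-(benzyloxy)-N-methoxy-N-methylpropanamide; 4 5-bromo-1,2,3-trimethoxybenzene
Product: 6 (2R)-2-(benzyloxy)-1-(3,4,5-trimethoxyphenyl)propan-1-one, via arylmagnesium bromide 5 (not isolated)
Conditions: 4, Mg, I2 (cat.), THF, reflux; then 3, THF, 0 °C; aq NH4Cl
Reagents that add atoms: none
Why: Weinreb ketone synthesis, in which the aryl Grignard reagent adds once to give a magnesium-chelated tetrahedral adduct that collapses to the ketone only on quench, preventing over-addition and keeping the enolisable C8 centre from meeting base as a ketone.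

Step 4
Reactants: 6 (2R)-2-(benzyloxy)-1-(3,4,5-trimethoxyphenyl)propan-1-one
Product: 7 (1S,2R)-2-(benzyloxy)-1-(3,4,5-trimethoxyphenyl)propan-1-ol
Conditions: Zn(BH4)2, Et2O, −20 °C; aq NH4Cl
Reagents that add atoms: none
Why: Chelation-controlled (Cram chelate) hydride reduction, in which zinc bridges the carbonyl and benzyloxy oxygens and hydride attacks the carbonyl face on the side of the C8 hydrogen rather than the methyl group, which should set C7 as S in the 1,2-anti (erythro) relationship.

Step 5
Reactants: 7 (1S,2R)-2-(benzyloxy)-1-(3,4,5-trimethoxyphenyl)propan-1-ol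
Product: 8 {[(1S,2R)-2-(benzyloxy)-1-(3,4,5-trimethoxyphenyl)propyl]oxy}(tert-butyl)dimethylsilane
Conditions: TBSOTf, 2,6-lutidine, CH2Cl2, −78 to 0 °C
Reagents that add atoms: tert-butyldimethylsilyl trifluoromethanesulfonate, CC(C)(C)[Si](C)(C)OS(=O)(=O)C(F)(F)F
Why: Silylation with a silyl triflate and a hindered pyridine base is fast even at a hindered benzylic carbinol and touches neither stereocentre; the silyl ether is chosen to survive hydrogenolysis, Mitsunobu coupling and neutral heating.

Step 6
Reactants: 8 {[(1S,2R)-2-(benzyloxy)-1-(3,4,5-trimethoxyphenyl)propyl]oxy}(tert-butyl)dimethylsilane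
Product: 9 (1S,2R)-1-[(tert-butyldimethylsilyl)oxy]-1-(3,4,5-trimethoxyphenyl)propan-2-ol
Conditions: H2 (1 atm), Pd/C, EtOAc, rt
Reagents that add atoms: none
Why: Hydrogenolysis of the benzyl alkyl ether over palladium in a neutral aprotic solvent should free the C8 hydroxyl, the bulky secondary silyl ether at C7 being far slower to cleave than the unhindered O–CH2Ph bond.

Step 7
Reactants: 10 galactaric acid
Product: 12 3-hydroxy-2-oxo-2H-pyran-6-carboxylic acid, via acetoxypyrone acid 11 (not isolated)
Conditions: Ac2O, pyridine, 90 °C; then aq HCl, 60 °C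
Reagents that add atoms: none
Why: Acetylation of the aldaric acid followed by lactonisation and two β-eliminations of acetate is the established dehydrative route to 3-acyloxy-2-pyrone-6-carboxylates, and mild acid hydrolysis of the enol acetate then frees the 3-hydroxyl; all four sugar stereocentres are destroyed, so none needs control.

Step 8
Reactants: 12 3-hydroxy-2-oxo-2H-pyran-6-carboxylic acid
Product: 13 methyl 3-hydroxy-2-oxo-2H-pyran-6-carboxylate
Conditions: MeOH, H2SO4 (cat.), reflux
Reagents that add atoms: methanol, CO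
Why: Fischer esterification in acidic methanol, conditions under which 2-pyrone lactones and the enolic 3-hydroxyl are stable, as in the preparation of methyl coumalate.

Step 9
Reactants: 9 (1S,2R)-1-[(tert-butyldimethylsilyl)oxy]-1-(3,4,5-trimethoxyphenyl)propan-2-ol; 13 methyl 3-hydroxy-2-oxo-2H-pyran-6-carboxylate
Product: 14 methyl 3-{[(1S,2S)-1-[(tert-butyldimethylsilyl)oxy]-1-(3,4,5-trimethoxyphenyl)propan-2-yl]oxy}-2-oxo-2H-pyran-6-carboxylate
Conditions: PPh3, DIAD, THF, 0 °C to rt
Reagents that add atoms: none
Why: Mitsunobu etherification, in which the acidic enolic hydroxyl of the pyrone displaces the oxyphosphonium leaving group at C8 in an SN2 reaction, so C8 is inverted from R to S while C7 is untouched.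

Step 10
Reactants: 14 methyl 3-{[(1S,2S)-1-[(tert-butyldimethylsilyl)oxy]-1-(3,4,5-trimethoxyphenyl)propan-2-yl]oxy}-2-oxo-2H-pyran-6-carboxylate; 15 1,1-dimethoxyethene
Product: 18 methyl 4-{[(1S,2S)-1-[(tert-butyldimethylsilyl)oxy]-1-(3,4,5-trimethoxyphenyl)propan-2-yl]oxy}-3-methoxybenzoate, via bicyclic lactone adduct 16 (not isolated), via dimethoxycyclohexadiene ester 17 (not isolated)
Conditions: 15 (10 equiv), toluene, 130 °C, sealed tube
Reagents that add atoms: none
Why: The ketene acetal should add across C3 and C6 of the pyrone in an inverse-electron-demand Diels–Alder reaction, its nucleophilic CH2 bonding to C6 (the C1'–C2' bond) and its acetal carbon to C3 (the C3'–C4' bond); the bridged lactone 16 then extrudes CO2 by cycloreversion and the 5,5-dimethoxycyclohexa-1,3-diene 17 loses methanol to give the arene. The closest known reaction type is the thermal benzannulation of ester-bearing 2-pyrones with 1,1-dialkoxyethenes to give alkoxybenzoates. Ring B, the only ring formed, is closed by intermolecular (4+2) cycloaddition, four carbons coming from the pyrone and two from the alkene, and becomes aromatic through the two eliminations. No lasting stereocentre is created, since the bridgehead centres of 16 vanish on aromatisation, and C7 and C8 carry no acidic hydrogen and should survive neutral heating. The selectivity needed is regiochemical: the lactone carbonyl makes C6 the electrophilic terminus and C3 the enolate-like terminus, and the C6 ester lowers the LUMO and withdraws inductively at C6. The C3 alkoxy donor slows the reaction and the conjugative pull of the ester toward C3 weakens this bias, which is why excess ketene acetal and 130 °C are specified.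

Step 11
Reactants: 18 methyl 4-{[(1S,2S)-1-[(tert-butyldimethylsilyl)oxy]-1-(3,4,5-trimethoxyphenyl)propan-2-yl]oxy}-3-methoxybenzoate
Product: 19 methyl 4-{[(1S,2S)-1-hydroxy-1-(3,4,5-trimethoxyphenyl)propan-2-yl]oxy}-3-methoxybenzoate
Conditions: Bu4NF, AcOH, THF, 0 °C to rt
Reagents that add atoms: none
Why: Fluoride-mediated desilylation cleaves the Si–O bond selectively while acetic acid buffering protects the methyl ester; no stereocentre is involved, so the (7S,8S) configuration is retained.

**Compound list**
1 | methyl (R)-lactate, methyl (2R)-2-hydroxypropanoate | C[C@@H](O)C(=O)OC | starting material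
2 | methyl (2R)-2-(benzyloxy)propanoate | C[C@@H](OCc1ccccc1)C(=O)OC | intermediate
3 | (2R)-2-(benzyloxy)-N-methoxy-N-methylpropanamide | C[C@@H](OCc1ccccc1)C(=O)N(C)OC | intermediate
4 | 5-bromo-1,2,3-trimethoxybenzene | COc1cc(Br)cc(OC)c1OC | starting material
5 | (3,4,5-trimethoxyphenyl)magnesium bromide | COc1cc([Mg]Br)cc(OC)c1OC | intermediate
6 | (2R)-2-(benzyloxy)-1-(3,4,5-trimethoxyphenyl)propan-1-one | C[C@@H](OCc1ccccc1)C(=O)c1cc(OC)c(OC)c(OC)c1 | intermediate
7 | (1S,2R)-2-(benzyloxy)-1-(3,4,5-trimethoxyphenyl)propan-1-ol | C[C@@H](OCc1ccccc1)[C@@H](O)c1cc(OC)c(OC)c(OC)c1 | intermediate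
8 | {[(1S,2R)-2-(benzyloxy)-1-(3,4,5-trimethoxyphenyl)propyl]oxy}(tert-butyl)dimethylsilane | C[C@@H](OCc1ccccc1)[C@@H](O[Si](C)(C)C(C)(C)C)c1cc(OC)c(OC)c(OC)c1 | intermediate
9 | (1S,2R)-1-[(tert-butyldimethylsilyl)oxy]-1-(3,4,5-trimethoxyphenyl)propan-2-ol | C[C@@H](O)[C@@H](O[Si](C)(C)C(C)(C)C)c1cc(OC)c(OC)c(OC)c1 | intermediate
10 | galactaric acid (mucic acid) | OC(=O)[C@H](O)[C@@H](O)[C@@H](O)[C@H](O)C(O)=O | starting material
11 | 3-acetoxy-2-oxo-2H-pyran-6-carboxylic acid (formed as its pyridinium salt) | CC(=O)OC1=CC=C(C(=O)O)OC1=O | intermediate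
12 | 3-hydroxy-2-oxo-2H-pyran-6-carboxylic acid | OC(=O)C1=CC=C(O)C(=O)O1 | intermediate
13 | methyl 3-hydroxy-2-oxo-2H-pyran-6-carboxylate | COC(=O)C1=CC=C(O)C(=O)O1 | intermediate
14 | methyl 3-{[(1S,2S)-1-[(tert-butyldimethylsilyl)oxy]-1-(3,4,5-trimethoxyphenyl)propan-2-yl]oxy}-2-oxo-2H-pyran-6-carboxylate | COC(=O)C1=CC=C(O[C@@H](C)[C@@H](O[Si](C)(C)C(C)(C)C)c2cc(OC)c(OC)c(OC)c2)C(=O)O1 | intermediate
15 | 1,1-dimethoxyethene | COC(=C)OC | starting material
16 | methyl 4-{[(1S,2S)-1-[(tert-butyldimethylsilyl)oxy]-1-(3,4,5-trimethoxyphenyl)propan-2-yl]oxy}-5,5-dimethoxy-3-oxo-2-oxabicyclo[2.2.2]oct-7-ene-1-carboxylate (bridgehead configuration not controlled) | COC(=O)C12CC(OC)(OC)C(O[C@@H](C)[C@@H](O[Si](C)(C)C(C)(C)C)c3cc(OC)c(OC)c(OC)c3)(C=C1)C(=O)O2 | intermediate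
17 | methyl 4-{[(1S,2S)-1-[(tert-butyldimethylsilyl)oxy]-1-(3,4,5-trimethoxyphenyl)propan-2-yl]oxy}-5,5-dimethoxycyclohexa-1,3-diene-1-carboxylate | COC(=O)C1=CC=C(O[C@@H](C)[C@@H](O[Si](C)(C)C(C)(C)C)c2cc(OC)c(OC)c(OC)c2)C(OC)(OC)C1 | intermediate
18 | methyl 4-{[(1S,2S)-1-[(tert-butyldimethylsilyl)oxy]-1-(3,4,5-trimethoxyphenyl)propan-2-yl]oxy}-3-methoxybenzoate | COC(=O)c1ccc(O[C@@H](C)[C@@H](O[Si](C)(C)C(C)(C)C)c2cc(OC)c(OC)c(OC)c2)c(OC)c1 | intermediate
19 | methyl 4-{[(1S,2S)-1-hydroxy-1-(3,4,5-trimethoxyphenyl)propan-2-yl]oxy}-3-methoxybenzoate | COC(=O)c1ccc(O[C@@H](C)[C@@H](O)c2cc(OC)c(OC)c(OC)c2)c(OC)c1 | target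

**Step count**
Total step count: 11.
Longest linear sequence: 9 steps (steps 1–6, 9, 10, 11, from methyl (R)-lactate). The pyrone branch is 2 steps (steps 7 and 8).

**Steps most likely to fail**

1. Step 10. The C3 alkoxy donor raises the pyrone LUMO, so the cycloaddition may be slow enough for the ketene acetal to oligomerise on prolonged heating. Regiocontrol may also erode, because conjugation of the C6 ester with C3 opposes the polarisation set by the lactone carbonyl. Fallback: setting out from alcohol 9, ring B would be brought in intact by Mitsunobu etherification (PPh3, DIAD, THF) with commercial methyl 4-hydroxy-3-methoxybenzoate. This gives the silyl ether 18 directly with inversion at C8 and rejoins the route at 18. This path makes no compound outside the list (none F0).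

2. Step 9. Activation of the C8 carbinol may be sluggish because it sits next to the bulky silyloxy-bearing benzylic carbon. The oxyphosphonium intermediate may eliminate instead of being displaced, or the silyl group may migrate from O7 to O8 before coupling. Fallback: setting out from 9, treatment with Tf2O and pyridine in CH2Cl2 at −30 °C would give (1S,2R)-1-[(tert-butyldimethylsilyl)oxy]-1-(3,4,5-trimethoxyphenyl)propan-2-yl trifluoromethanesulfonate F1. This is displaced by the cesium salt of 13 (Cs2CO3, MeCN, −20 °C to rt) in an SN2 reaction with inversion, returning to the route at 14.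

3. Step 6. Hydrogenolysis of the electron-rich benzylic C7–O bond, or loss of the silyl group on the palladium surface, may compete with debenzylation. Fallback: an oxidatively removable ether replaces the benzyl group. Setting out from 1, 4-methoxybenzyl 2,2,2-trichloroacetimidate with catalytic camphorsulfonic acid would give methyl (2R)-2-[(4-methoxybenzyl)oxy]propanoate F2. The operations of steps 2–5 applied to it would give in turn:
   - (2R)-N-methoxy-2-[(4-methoxybenzyl)oxy]-N-methylpropanamide F3;
   - (2R)-2-[(4-methoxybenzyl)oxy]-1-(3,4,5-trimethoxyphenyl)propan-1-one F4, with Grignard reagent 5;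
   - (1S,2R)-2-[(4-methoxybenzyl)oxy]-1-(3,4,5-trimethoxyphenyl)propan-1-ol F5, by the same chelation-controlled reduction;
   - tert-butyl({(1S,2R)-2-[(4-methoxybenzyl)oxy]-1-(3,4,5-trimethoxyphenyl)propyl}oxy)dimethylsilane F6.

   DDQ in CH2Cl2/pH 7 buffer at 0 °C would then remove the 4-methoxybenzyl group without hydrogen and return to the route at 9.

**Further compounds**
F0 | step 10 | none | none
F1 | step 9 | (1S,2R)-1-[(tert-butyldimethylsilyl)oxy]-1-(3,4,5-trimethoxyphenyl)propan-2-yl trifluoromethanesulfonate | C[C@@H](OS(=O)(=O)C(F)(F)F)[C@@H](O[Si](C)(C)C(C)(C)C)c1cc(OC)c(OC)c(OC)c1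
F2 | step 6 | methyl (2R)-2-[(4-methoxybenzyl)oxy]propanoate | C[C@@H](OCc1ccc(OC)cc1)C(=O)OC
F3 | step 6 | (2R)-N-methoxy-2-[(4-methoxybenzyl)oxy]-N-methylpropanamide | C[C@@H](OCc1ccc(OC)cc1)C(=O)N(C)OC
F4 | step 6 | (2R)-2-[(4-methoxybenzyl)oxy]-1-(3,4,5-trimethoxyphenyl)propan-1-one | C[C@@H](OCc1ccc(OC)cc1)C(=O)c1cc(OC)c(OC)c(OC)c1
F5 | step 6 | (1S,2R)-2-[(4-methoxybenzyl)oxy]-1-(3,4,5-trimethoxyphenyl)propan-1-ol | C[C@@H](OCc1ccc(OC)cc1)[C@@H](O)c1cc(OC)c(OC)c(OC)c1
F6 | step 6 | tert-butyl({(1S,2R)-2-[(4-methoxybenzyl)oxy]-1-(3,4,5-trimethoxyphenyl)propyl}oxy)dimethylsilane | C[C@@H](OCc1ccc(OC)cc1)[C@@H](O[Si](C)(C)C(C)(C)C)c1cc(OC)c(OC)c(OC)c1
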